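## Retrosynthetic overview

1. The (1E,3E)-diene is cut at its central C–C bond: a Suzuki–Miyaura union of oxolane alkenylboronate 12 with iodovinyl isocoumarin 22 is the last step, with no protecting group left to remove.
2. Oxolane ring (O1, C2 with the dienyl arm, C3 with OH, C4 = CH2, C5 with CH3): the C5 methyl and C5–H come from MeLi addition to γ-lactone 7 and oxocarbenium reduction. O1 comes from Baeyer–Villiger oxidation of cyclobutanone 6. Cyclobutanone 6 comes from a [2+2] cycloaddition of vinylketene with vinyl ether 3 of a bought chiral alcohol, which makes C5–C4 and C2–C3 together.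
3. Enabling feature: the hydroxyl sits on C3, so C2–C3–C4–C5 of the oxolane is a 3-alkoxycyclobutanone in disguise (C5 = carbonyl carbon, C4 = CH2, C3 = O-bearing enol ether carbon, C2 = ketene α-carbon with the alkenyl arm). O1 is the atom a Baeyer–Villiger step inserts between C5 and C2, and the cis C2/C3 relationship is the kinetic outcome of a ketene cycloaddition.
4. Isocoumarin: chlorination of methyl orsellinate, lateral lithiation and acylation with a glyoxylate acetal, enol lactonisation (closes the pyranone ring), Takai olefination.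
5. Ring order: cyclobutanone → γ-lactone → oxolane (fragment 1); pyranone ring on the preformed chlororesorcinol arene (fragment 2); diene last.

Key step: step 2

Remark: the sense of facial induction in step 2 is deduced from the s-trans, C–H-eclipsed conformer of enol ether 3; both enantiomers of alcohol 1 are commercial, and the diastereomers should be separable at lactone 7, where the configuration can be confirmed before the route continues.

## Route

Step 1
Reactants: 1 (S)-1-(2,4,6-triisopropylphenyl)ethanol; 2 vinyl acetate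
Product: 3 (S)-1,3,5-triisopropyl-2-[1-(vinyloxy)ethyl]benzene
Conditions: [Ir(cod)Cl]2 (1 mol %), Na2CO3 (0.6 equiv), 2 (2 equiv), toluene, 100 °C
Reagents that add atoms: none
Why: Iridium-catalysed transfer vinylation of a secondary alcohol by vinyl acetate proceeds by addition–elimination at the vinyl group, so the carbinol C–O bond and its (S) configuration are untouched.

Step 2
Reactants: 3 (S)-1,3,5-triisopropyl-2-[1-(vinyloxy)ethyl]benzene; 4 (E)-but-2-enoyl chloride
Product: 6 (2S,3S)-3-[(S)-1-(2,4,6-triisopropylphenyl)ethoxy]-2-vinylcyclobutan-1-one, via vinylketene 5 (not isolated)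
Conditions: Et3N (3.5 equiv), CH2Cl2, 40 °C, 4 (3 equiv) added over 8 h; short Florisil plug, used at once
Reagents that add atoms: none
Why: Et3N converts 4 (through its acylammonium salt, by γ-deprotonation) into vinylketene 5, which is trapped as it forms by the electron-rich vinyl ether 3 in a thermal ketene–alkene [2+2] cycloaddition; the closest known reactions are the cycloadditions of in situ aldoketenes and of vinylketene with alkyl vinyl ethers (giving 3-alkoxycyclobutanones) and of ketenes with enol ethers of this same auxiliary alcohol. The cyclobutanone closes in one asynchronous, polarity-matched [π2s+π2a]-type event: the nucleophilic CH2 terminus of the enol ether bonds to the ketene carbonyl carbon (the later C5–C4 bond) and the incipient enolate carbon collapses onto the oxocarbenium-like O-bearing carbon (formally a 4-exo-trig closure, the later C2–C3 bond). The alkoxy-bearing stereocentre is set by the auxiliary: in the s-trans enol ether with the carbinol C–H eclipsing the O–vinyl bond, the 2,4,6-triisopropylphenyl group covers one face and the ketene adds to the other, which for the (S)-alcohol should give the 3S centre. The α-stereocentre follows from the kinetic preference of monosubstituted ketenes to approach with their hydrogen, not the larger vinyl group, turned toward the alkene, so vinyl and alkoxy should end up cis (2S). The step needs regioselectivity (secured by the enol ether polarisation), periselectivity for the ketene C=C over a [4+2] mode (usual for vinylketene with simple enol ethers) and survival of the kinetic cis isomer, for which slow addition of 4, a modest temperature and immediate oxidation of 6 are used.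

Step 3
Reactants: 6 (2S,3S)-3-[(S)-1-(2,4,6-triisopropylphenyl)ethoxy]-2-vinylcyclobutan-1-one
Product: 7 (4S,5S)-4-[(S)-1-(2,4,6-triisopropylphenyl)ethoxy]-5-vinyldihydrofuran-2(3H)-one
Conditions: mCPBA (1.2 equiv), NaHCO3 (3 equiv), CH2Cl2, 0 °C
Reagents that add atoms: mCPBA, OOC(=O)c1cccc(Cl)c1
Why: Baeyer–Villiger oxidation of the strained cyclobutanone is much faster than epoxidation of the monosubstituted vinyl group, and the secondary allylic α-carbon migrates in preference to CH2 with retention, which places the ring oxygen between the former carbonyl carbon and the vinyl-bearing carbon.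

Step 4
Reactants: 7 (4S,5S)-4-[(S)-1-(2,4,6-triisopropylphenyl)ethoxy]-5-vinyldihydrofuran-2(3H)-one
Product: 8 (4S,5S)-2-methyl-4-[(S)-1-(2,4,6-triisopropylphenyl)ethoxy]-5-vinyltetrahydrofuran-2-ol (anomeric mixture)
Conditions: MeLi (1.1 equiv), THF, −78 °C; then aq. NH4Cl
Reagents that add atoms: methyllithium, [Li]C
Why: Methyllithium adds once to the γ-lactone carbonyl at −78 °C because the lithium hemiketal alkoxide is stable until the quench (1,2-addition of an organolithium to a 3-O-protected 1,4-lactone); the new anomeric centre is not controlled and is removed in step 5.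

Step 5
Reactants: 8 (4S,5S)-2-methyl-4-[(S)-1-(2,4,6-triisopropylphenyl)ethoxy]-5-vinyltetrahydrofuran-2-ol
Product: 9 (2S,3S,5S)-5-methyl-3-[(S)-1-(2,4,6-triisopropylphenyl)ethoxy]-2-vinyltetrahydrofuran
Conditions: Et3SiH (3 equiv), BF3·OEt2 (2 equiv), CH2Cl2, −78 °C
Reagents that add atoms: none
Why: Lewis acid ionisation of the hemiketal gives the five-membered oxocarbenium ion, which triethylsilane reduces by inside attack on the envelope that holds the C3 alkoxy group pseudoaxial (the selectivity known for 3-alkoxy five-membered oxocarbenium ions), so hydrogen should enter cis to the alkoxy and vinyl groups and the methyl group end up trans to both (5S).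

Step 6
Reactants: 9 (2S,3S,5S)-5-methyl-3-[(S)-1-(2,4,6-triisopropylphenyl)ethoxy]-2-vinyltetrahydrofuran
Product: 10 (2S,3S,5S)-5-methyl-2-vinyltetrahydrofuran-3-ol
Conditions: CF3CO2H/CH2Cl2 (1:4), 0 °C; then aq. NaHCO3
Reagents that add atoms: none
Why: The hindered, electron-rich secondary benzylic ether is cleaved by trifluoroacetic acid through the 1-arylethyl cation (SN1/E1), while the unactivated allylic oxolane ether should not ionise at 0 °C; no oxolane stereocentre is involved.

Step 7
Reactants: 10 (2S,3S,5S)-5-methyl-2-vinyltetrahydrofuran-3-ol; 11 4,4,5,5-tetramethyl-2-vinyl-1,3,2-dioxaborolane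
Product: 12 (2S,3S,5S)-5-methyl-2-[(E)-2-(4,4,5,5-tetramethyl-1,3,2-dioxaborolan-2-yl)vinyl]tetrahydrofuran-3-ol
Conditions: second-generation Hoveyda–Grubbs catalyst, RuCl2(H2IMes)(=CH-C6H4-2-OiPr) (5 mol %), 11 (3 equiv), CH2Cl2, 40 °C
Reagents that add atoms: none
Why: Olefin cross-metathesis of the terminal vinyl group with excess vinylboronic acid pinacol ester should give the (E)-alkenylboronate under thermodynamic control and tolerates the free secondary hydroxyl.

Step 8
Reactants: 13 methyl 2,4-dihydroxy-6-methylbenzoate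
Product: 14 methyl 3-chloro-4,6-dihydroxy-2-methylbenzoate
Conditions: SO2Cl2 (1.05 equiv), Et2O, 0 °C
Reagents that add atoms: sulfuryl chloride, O=S(=O)(Cl)Cl
Why: Electrophilic aromatic chlorination of an orsellinate with sulfuryl chloride takes place ortho to the free 4-hydroxyl and para to the hydrogen-bonded 2-hydroxyl (next to the methyl group) rather than between the two oxygens, as is usual for orsellinates and orcinaldehydes.

Step 9
Reactants: 14 methyl 3-chloro-4,6-dihydroxy-2-methylbenzoate
Product: 15 methyl 4,6-bis(benzyloxy)-3-chloro-2-methylbenzoate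
Conditions: BnBr (2.5 equiv), K2CO3 (3 equiv), DMF, 60 °C
Reagents that add atoms: benzyl bromide, BrCc1ccccc1
Why: Williamson etherification of both phenols gives base-stable benzyl ethers that survive steps 10–12 and can later be removed without hydrogenation.

Step 10
Reactants: 15 methyl 4,6-bis(benzyloxy)-3-chloro-2-methylbenzoate; 16 ethyl 2,2-diethoxyacetate
Product: 18 methyl 4,6-bis(benzyloxy)-3-chloro-2-(3,3-diethoxy-2-oxopropyl)benzoate, via lithiated toluate 17 (not isolated)
Conditions: LDA (2.2 equiv), THF, −78 °C; then 16 (1.2 equiv), −78 → −40 °C; aq. NH4Cl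
Reagents that add atoms: none
Why: Lateral lithiation of the o-toluate at the benzylic methyl (activated by the ortho ester) and Claisen-type acylation by the activated α,α-dialkoxy ester give the benzyl ketone, and the second equivalent of base stores it as its enolate and so prevents over-addition.

Step 11
Reactants: 18 methyl 4,6-bis(benzyloxy)-3-chloro-2-(3,3-diethoxy-2-oxopropyl)benzoate
Product: 20 6,8-bis(benzyloxy)-5-chloro-1-oxo-1H-isochromene-3-carbaldehyde, via acetal isocoumarin 19 (not isolated)
Conditions: TsOH·H2O (0.2 equiv), toluene, 90 °C; then 2 M HCl, THF, 25 °C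
Reagents that add atoms: water, O
Why: Acid-catalysed enol lactonisation (the oxygen of the aryl-conjugated enol attacks the ortho ester, 6-exo-trig, with loss of methanol) closes the pyranone ring, and the acetal, now on an enol ether carbon, is then hydrolysed by aqueous acid to the aldehyde.

Step 12
Reactants: 20 6,8-bis(benzyloxy)-5-chloro-1-oxo-1H-isochromene-3-carbaldehyde
Product: 21 (E)-6,8-bis(benzyloxy)-5-chloro-3-(2-iodovinyl)-1H-isochromen-1-one
Conditions: CrCl2 (6 equiv), CHI3 (2 equiv), THF, 0 → 25 °C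
Reagents that add atoms: iodoform, IC(I)I
Why: Takai olefination converts the aldehyde into the (E)-iodoalkene through anti-elimination from the gem-dichromium adduct and leaves the lactone, aryl chloride and benzyl ethers alone.

Step 13
Reactants: 21 (E)-6,8-bis(benzyloxy)-5-chloro-3-(2-iodovinyl)-1H-isochromen-1-one
Product: 22 (E)-5-chloro-6,8-dihydroxy-3-(2-iodovinyl)-1H-isochromen-1-one
Conditions: BCl3 (5 equiv), C6HMe5 (6 equiv), CH2Cl2, −78 → 0 °C
Reagents that add atoms: none
Why: BCl3 with pentamethylbenzene as a non-Lewis-basic cation scavenger cleaves aryl benzyl ethers at low temperature without touching the iodoalkene, the aryl chloride or the enol lactone.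

Step 14
Reactants: 12 (2S,3S,5S)-5-methyl-2-[(E)-2-(4,4,5,5-tetramethyl-1,3,2-dioxaborolan-2-yl)vinyl]tetrahydrofuran-3-ol; 22 (E)-5-chloro-6,8-dihydroxy-3-(2-iodovinyl)-1H-isochromen-1-one
Product: 23 5-chloro-6,8-dihydroxy-3-[(1E,3E)-4-[(2S,3S,5S)-3-hydroxy-5-methyltetrahydrofuran-2-yl]buta-1,3-dien-1-yl]-1H-isochromen-1-one
Conditions: Pd(PPh3)4 (5 mol %), K3PO4 (4 equiv), THF/H2O (4:1), degassed, 25 °C; work-up with pH 6 phosphate buffer
Reagents that add atoms: none
Why: Suzuki–Miyaura coupling of an (E)-alkenyl iodide with an (E)-alkenylboronate proceeds with retention at both alkenes to give the (1E,3E)-diene, and mild aqueous phosphate at 25 °C tolerates the phenols (as phenoxides, which also deactivate the lactone carbonyl) and the secondary alcohol.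

## Compound list

1 | (S)-1-(2,4,6-triisopropylphenyl)ethanol | C[C@H](O)c1c(C(C)C)cc(C(C)C)cc1C(C)C | starting material
2 | vinyl acetate | CC(=O)OC=C | starting material
3 | (S)-1,3,5-triisopropyl-2-[1-(vinyloxy)ethyl]benzene | C[C@H](OC=C)c1c(C(C)C)cc(C(C)C)cc1C(C)C | intermediate
4 | (E)-but-2-enoyl chloride | C/C=C/C(=O)Cl | starting material
5 | vinylketene (buta-1,3-dien-1-one) | C=CC=C=O | intermediate
6 | (2S,3S)-3-[(S)-1-(2,4,6-triisopropylphenyl)ethoxy]-2-vinylcyclobutan-1-one | O=C1C[C@H](O[C@@H](C)c2c(C(C)C)cc(C(C)C)cc2C(C)C)[C@@H]1C=C | intermediate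
7 | (4S,5S)-4-[(S)-1-(2,4,6-triisopropylphenyl)ethoxy]-5-vinyldihydrofuran-2(3H)-one | O=C1C[C@H](O[C@@H](C)c2c(C(C)C)cc(C(C)C)cc2C(C)C)[C@H](C=C)O1 | intermediate
8 | (4S,5S)-2-methyl-4-[(S)-1-(2,4,6-triisopropylphenyl)ethoxy]-5-vinyltetrahydrofuran-2-ol | CC1(O)C[C@H](O[C@@H](C)c2c(C(C)C)cc(C(C)C)cc2C(C)C)[C@H](C=C)O1 | intermediate
9 | (2S,3S,5S)-5-methyl-3-[(S)-1-(2,4,6-triisopropylphenyl)ethoxy]-2-vinyltetrahydrofuran | C[C@H]1C[C@H](O[C@@H](C)c2c(C(C)C)cc(C(C)C)cc2C(C)C)[C@H](C=C)O1 | intermediate
10 | (2S,3S,5S)-5-methyl-2-vinyltetrahydrofuran-3-ol | C[C@H]1C[C@H](O)[C@H](C=C)O1 | intermediate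
11 | 4,4,5,5-tetramethyl-2-vinyl-1,3,2-dioxaborolane | C=CB1OC(C)(C)C(C)(C)O1 | starting material
12 | (2S,3S,5S)-5-methyl-2-[(E)-2-(4,4,5,5-tetramethyl-1,3,2-dioxaborolan-2-yl)vinyl]tetrahydrofuran-3-ol | C[C@H]1C[C@H](O)[C@H](/C=C/B2OC(C)(C)C(C)(C)O2)O1 | intermediate
13 | methyl 2,4-dihydroxy-6-methylbenzoate | COC(=O)c1c(C)cc(O)cc1O | starting material
14 | methyl 3-chloro-4,6-dihydroxy-2-methylbenzoate | COC(=O)c1c(C)c(Cl)c(O)cc1O | intermediate
15 | methyl 4,6-bis(benzyloxy)-3-chloro-2-methylbenzoate | COC(=O)c1c(C)c(Cl)c(OCc2ccccc2)cc1OCc1ccccc1 | intermediate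
16 | ethyl 2,2-diethoxyacetate | CCOC(=O)C(OCC)OCC | starting material
17 | methyl 4,6-bis(benzyloxy)-3-chloro-2-(lithiomethyl)benzoate (lithiated toluate) | COC(=O)c1c(C[Li])c(Cl)c(OCc2ccccc2)cc1OCc1ccccc1 | intermediate
18 | methyl 4,6-bis(benzyloxy)-3-chloro-2-(3,3-diethoxy-2-oxopropyl)benzoate | COC(=O)c1c(CC(=O)C(OCC)OCC)c(Cl)c(OCc2ccccc2)cc1OCc1ccccc1 | intermediate
19 | 6,8-bis(benzyloxy)-5-chloro-3-(diethoxymethyl)-1H-isochromen-1-one (acetal isocoumarin) | CCOC(OCC)c1cc2c(Cl)c(OCc3ccccc3)cc(OCc3ccccc3)c2c(=O)o1 | intermediate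
20 | 6,8-bis(benzyloxy)-5-chloro-1-oxo-1H-isochromene-3-carbaldehyde | O=Cc1cc2c(Cl)c(OCc3ccccc3)cc(OCc3ccccc3)c2c(=O)o1 | intermediate
21 | (E)-6,8-bis(benzyloxy)-5-chloro-3-(2-iodovinyl)-1H-isochromen-1-one | I/C=C/c1cc2c(Cl)c(OCc3ccccc3)cc(OCc3ccccc3)c2c(=O)o1 | intermediate
22 | (E)-5-chloro-6,8-dihydroxy-3-(2-iodovinyl)-1H-isochromen-1-one | I/C=C/c1cc2c(Cl)c(O)cc(O)c2c(=O)o1 | intermediate
23 | 5-chloro-6,8-dihydroxy-3-[(1E,3E)-4-[(2S,3S,5S)-3-hydroxy-5-methyltetrahydrofuran-2-yl]buta-1,3-dien-1-yl]-1H-isochromen-1-one | C[C@H]1C[C@H](O)[C@H](/C=C/C=C/c2cc3c(Cl)c(O)cc(O)c3c(=O)o2)O1 | target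

## Step count and risks

Total steps: 14 (steps 1–7 oxolane fragment, steps 8–13 isocoumarin fragment, step 14 union).
Longest linear sequence: 8 steps (steps 1–7 and 14).

Steps most likely to fail:

1. Step 2. What may go wrong: base-mediated epimerisation or conjugation at the doubly activated (α-keto and allylic) carbon of the cycloadduct, together with oligomerisation of vinylketene, would erode the cis relationship and the yield. Fallback: the route is left at vinyl ether 3 and a ketene with a masked vinyl group is used. 4-(Phenylselanyl)butanoyl chloride F1 (from the corresponding acid and oxalyl chloride) with Et3N gives the ordinary alkylketene 4-(phenylselanyl)but-1-en-1-one F2 in situ. Its [2+2] cycloaddition with 3 should give (2S,3S)-2-[2-(phenylselanyl)ethyl]-3-[(S)-1-(2,4,6-triisopropylphenyl)ethoxy]cyclobutan-1-one F3, whose α-carbon is no longer allylic. Excess mCPBA with NaHCO3 then effects Baeyer–Villiger oxidation and selenide oxidation in one flask to (4S,5S)-5-[2-(phenylseleninyl)ethyl]-4-[(S)-1-(2,4,6-triisopropylphenyl)ethoxy]dihydrofuran-2(3H)-one F4. On warming to 25 °C with iPr2NH this undergoes selenoxide syn-elimination to the vinyl group, and the sequence comes back to the route at lactone 7.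

2. Step 5. What may go wrong: poor facial selectivity in hydride delivery to the oxocarbenium ion, if steric approach control by the bulky ether and the vinyl group (both on the face that must be attacked) competes with the stereoelectronic preference. Fallback: the route is left at lactone 7 and C5 is set by a cyclisation that is trans-selective on its own. DIBAL-H at −78 °C gives (4S,5S)-4-[(S)-1-(2,4,6-triisopropylphenyl)ethoxy]-5-vinyltetrahydrofuran-2-ol F5. Wittig methylenation (Ph3P=CH2) opens it to (3S,4S)-4-[(S)-1-(2,4,6-triisopropylphenyl)ethoxy]hepta-1,6-dien-3-ol F6. Mukaiyama aerobic oxidative cyclisation (Co(modp)2, a divalent cobalt complex, O2, t-BuOOH, i-PrOH, 50 °C) closes the 2,5-trans oxolane [(2R,4S,5S)-4-[(S)-1-(2,4,6-triisopropylphenyl)ethoxy]-5-vinyltetrahydrofuran-2-yl]methanol F7. Tosylation gives [(2R,4S,5S)-4-[(S)-1-(2,4,6-triisopropylphenyl)ethoxy]-5-vinyltetrahydrofuran-2-yl]methyl 4-methylbenzenesulfonate F8, and LiBHEt3 reduces the tosylate to the methyl group, which comes back to the route at compound 9.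

3. Step 14. What may go wrong: opening of the enol lactone by aqueous base, protodeboronation of 12, or stalling of transmetalation through phenoxide coordination to palladium. Fallback: the route is left at iodide 22 and the union is run on silyl-protected phenols. TIPSOTf with 2,6-lutidine gives (E)-5-chloro-3-(2-iodovinyl)-6,8-bis[(triisopropylsilyl)oxy]-1H-isochromen-1-one F9. Suzuki–Miyaura coupling of F9 with boronate 12 (Pd(PPh3)4, aq. K3PO4, THF, 25 °C) gives 5-chloro-3-[(1E,3E)-4-[(2S,3S,5S)-3-hydroxy-5-methyltetrahydrofuran-2-yl]buta-1,3-dien-1-yl]-6,8-bis[(triisopropylsilyl)oxy]-1H-isochromen-1-one F10. Buffered fluoride (TBAF/AcOH, THF, 0 °C) removes both aryl silyl ethers and comes back to the route at target 23.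

## Further compounds

F1 | step 2 | 4-(phenylselanyl)butanoyl chloride | O=C(Cl)CCC[Se]c1ccccc1
F2 | step 2 | 4-(phenylselanyl)but-1-en-1-one | O=C=CCC[Se]c1ccccc1
F3 | step 2 | (2S,3S)-2-[2-(phenylselanyl)ethyl]-3-[(S)-1-(2,4,6-triisopropylphenyl)ethoxy]cyclobutan-1-one | O=C1C[C@H](O[C@@H](C)c2c(C(C)C)cc(C(C)C)cc2C(C)C)[C@@H]1CC[Se]c1ccccc1
F4 | step 2 | (4S,5S)-5-[2-(phenylseleninyl)ethyl]-4-[(S)-1-(2,4,6-triisopropylphenyl)ethoxy]dihydrofuran-2(3H)-one | O=C1C[C@H](O[C@@H](C)c2c(C(C)C)cc(C(C)C)cc2C(C)C)[C@H](CC[Se](=O)c2ccccc2)O1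
F5 | step 5 | (4S,5S)-4-[(S)-1-(2,4,6-triisopropylphenyl)ethoxy]-5-vinyltetrahydrofuran-2-ol | OC1C[C@H](O[C@@H](C)c2c(C(C)C)cc(C(C)C)cc2C(C)C)[C@H](C=C)O1
F6 | step 5 | (3S,4S)-4-[(S)-1-(2,4,6-triisopropylphenyl)ethoxy]hepta-1,6-dien-3-ol | C=CC[C@H](O[C@@H](C)c1c(C(C)C)cc(C(C)C)cc1C(C)C)[C@@H](O)C=C
F7 | step 5 | [(2R,4S,5S)-4-[(S)-1-(2,4,6-triisopropylphenyl)ethoxy]-5-vinyltetrahydrofuran-2-yl]methanol | OC[C@H]1C[C@H](O[C@@H](C)c2c(C(C)C)cc(C(C)C)cc2C(C)C)[C@H](C=C)O1
F8 | step 5 | [(2R,4S,5S)-4-[(S)-1-(2,4,6-triisopropylphenyl)ethoxy]-5-vinyltetrahydrofuran-2-yl]methyl 4-methylbenzenesulfonate | Cc1ccc(cc1)S(=O)(=O)OC[C@H]1C[C@H](O[C@@H](C)c2c(C(C)C)cc(C(C)C)cc2C(C)C)[C@H](C=C)O1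
F9 | step 14 | (E)-5-chloro-3-(2-iodovinyl)-6,8-bis[(triisopropylsilyl)oxy]-1H-isochromen-1-one | I/C=C/c1cc2c(Cl)c(O[Si](C(C)C)(C(C)C)C(C)C)cc(O[Si](C(C)C)(C(C)C)C(C)C)c2c(=O)o1
F10 | step 14 | 5-chloro-3-[(1E,3E)-4-[(2S,3S,5S)-3-hydroxy-5-methyltetrahydrofuran-2-yl]buta-1,3-dien-1-yl]-6,8-bis[(triisopropylsilyl)oxy]-1H-isochromen-1-one | C[C@H]1C[C@H](O)[C@H](/C=C/C=C/c2cc3c(Cl)c(O[Si](C(C)C)(C(C)C)C(C)C)cc(O[Si](C(C)C)(C(C)C)C(C)C)c3c(=O)o2)O1
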